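Target cannot fall in a closed flask at constant temperature if nothing consumes it, yet the north-west run reads 0.367 M at 13 min and 0.344 M at 15 min.

| setting | west | north-west | south-west | north-east |
|---|---|---|---|---|
| starting material | 0.500 M | 0.500 M | 0.250 M | 0.500 M |
| catalyst | 0.00100 M | 0.00150 M | 0.00100 M | 0.00100 M |
| time |  |  |  | 30 min |

| west run: time / min | west run: [target] / M | north-west run: time / min | north-west run: [target] / M | south-west run: time / min | south-west run: [target] / M |
|---|---|---|---|---|---|
| 1.9 | 0.065 | 1.9 | 0.140 | 1.9 | 0.054 |
| 3.8 | 0.123 | 3.8 | 0.251 | 3.8 | 0.086 |
| 5.6 | 0.167 | 5.6 | 0.327 | 5.6 | 0.118 |
| 7.5 | 0.215 | 7.5 | 0.379 | 7.5 | 0.150 |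
| 9.4 | 0.241 | 9.4 | 0.385 | 9.4 | 0.154 |
| 11 | 0.272 | 11 | 0.384 | 11 | 0.163 |
| 13 | 0.296 | 13 | 0.367 | 13 | 0.172 |
| 15 | 0.308 | 15 | 0.344 | 15 | 0.166 |

(each reading ± 0.003 M)

- Overall: starting material -> target, with catalyst as catalyst.
- Constant volume, constant temperature.
- The analysis sees a species whether free or bound.
- An order is taken over about fifteen percent of the charge, up and down.

- the power of [catalyst] that the first rate follows, about the charge of the west run; measure it at two percent of starting material made into target
- the power of [starting material] that the first rate follows, about the charge of the west run; measure it at two percent of starting material made into target (one fixed amount of target, the same in the runs compared)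
- target in the north-east run at 30 min, as a share of the starting material charged

Turn the north-east question round. For that run to end near its full charge, target would have to last, so the later of those two north-west readings could not lie below the earlier one by more than their scatter. They differ by 0.0230 M, which is 5.42 standard deviations of such a difference.

So freeze the loss. Divide the logarithm of the ratio of these two readings by the time between them, and read 0.0324 /min: this is the loss constant, the share of target lost per minute as read from the net fall between two scattered readings, taken as a first-order rate constant.

Now make my own reckoning for the north-east run, whose charge equals the west run's. The west run reads 0.241 M at 9.4 min, about half its charge, so take that time as the average birth of target. Assume the whole charge has turned by 30 min. On these assumptions target waits 20.6 min on average, and the share surviving is 51.3 %, which is my estimate of the yield.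

By its own reckoning, the forecast gives 49 %, within 42 % to 56 %, with orders 1.9 in catalyst and 0.3 in starting material, and it states: “The north-west fall after its peak shows target being lost”. Its yield is lower than my 51.3 %.

    catalyst + starting material ⇌ catalyst-substrate complex, settled at all times (1.530 /M)
    catalyst-substrate complex + catalyst → target + 2 catalyst (1.716 × 10⁵ /M/min)
    target → decomposed product (0.03444 /min)
    2 starting material ⇌ idle substrate dimer, settled at all times (1.580 /M)

The north-east run gives 49.3 %; about the charge of the west run, the first rate follows orders of 2.0 in catalyst and 0.30 in starting material. A fit of the main steps alone forecasts 88.3 % for the north-east run. Now put the loss constant to the south-west run, which did not supply it. That run reads 0.118 M at 5.6 min, about half its charge of 0.250 M, so take that time as the average birth of target and assume the whole charge has turned by 15 min. The charge, reduced by the survival share over the 9.40 min between, gives an estimate of 0.184 M, higher than the south-west reading of 0.166 M at 15 min.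

The readings come from a simulation for substances that don't exist.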